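The six carbons of the 2-methyl-6-alkyl-1,4-benzoquinone ring stay open until the end and are closed in one annulation from three pieces. These are the terminal alkyne of an acyclic 1,4-enyne diol (ring C-5 and C-6, the chain on C-6), a trans-propenyl(methoxy)carbene chromium complex (C-4, C-3, C-2 and its methyl) and one CO ligand (C-1). The feature exploited is that the C-1 carbonyl is flanked by both carbon substituents while the C-4 carbonyl is flanked by two CH, the native regiochemistry of a Dötz benzannulation; oxidative work-up gives the quinone. The precursor comes from farnesyl bromide, its syn-diol set by Sharpless epoxidation and palladium-mediated CO2 insertion with retention.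

Key step: step 10

Remark: chain carbons are numbered C-1' (on the ring) to C-16'; the quinone oxygen on C-4 is assumed to come from water in the oxidative demethylation, the methoxy oxygen leaving as methanol.

Step 1
Reactants: 1 (2E,6E)-farnesyl bromide; 2 ethynyltrimethylsilane
Product: 4 trimethyl[(4E,8E)-5,9,13-trimethyltetradeca-4,8,12-trien-1-yn-1-yl]silane, via bromo[(trimethylsilyl)ethynyl]magnesium 3 (not isolated)
Conditions: 2, EtMgBr, THF, 0 °C to rt; then 1, CuBr·SMe2 (5 mol%), THF, 0 °C to 40 °C
Reagents that add atoms: none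
Why: Copper-catalysed coupling of an alkynylmagnesium halide with a primary allylic bromide should substitute at the unhindered terminus (SN2 over SN2'), which keeps the 2E geometry and gives the skipped enyne.

Step 2
Reactants: 4 silyl enyne
Product: 5 (2E,6E,10E)-2,6,10-trimethyl-14-(trimethylsilyl)tetradeca-2,6,10-trien-13-yn-1-ol
Conditions: SeO2 (0.3 equiv), t-BuOOH (3 equiv), salicylic acid (0.1 equiv), CH2Cl2, 0 °C to rt; stopped at partial conversion, 4 recovered
Reagents that add atoms: tert-butyl hydroperoxide, CC(C)(C)OO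
Why: Riley-type SeO2/t-BuOOH allylic oxidation (ene reaction, then [2,3]-sigmatropic shift) should attack the (E)-methyl of the terminal isopropylidene unit, the most accessible alkene, while the bulky silyl group shields the propargylic CH2; the E geometry obtained decides which carbon later carries the methyl group at C-11'.

Step 3
Reactants: 5 allylic alcohol
Product: 6 [(2S,3S)-3-[(3E,7E)-3,7-dimethyl-11-(trimethylsilyl)undeca-3,7-dien-10-yn-1-yl]-2-methyloxiran-2-yl]methanol
Conditions: Ti(OiPr)4 (10 mol%), L-(+)-diethyl tartrate (12 mol%), t-BuOOH, 4 Å molecular sieves, CH2Cl2, −20 °C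
Reagents that add atoms: tert-butyl hydroperoxide, CC(C)(C)OO
Why: Katsuki–Sharpless asymmetric epoxidation acts only on the allylic alcohol, and with L-(+)-tartrate the oxygen should be delivered to the face that gives the (2S,3S)-epoxy alcohol, so C-10' and C-11' are both set by reagent control.

Step 4
Reactants: 6 epoxy alcohol
Product: 7 (2R,3S)-3-[(3E,7E)-3,7-dimethyl-11-(trimethylsilyl)undeca-3,7-dien-10-yn-1-yl]-2-methyloxirane-2-carbaldehyde
Conditions: Pr4N[RuO4] (5 mol%), N-methylmorpholine N-oxide, 4 Å molecular sieves, CH2Cl2, rt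
Reagents that add atoms: none
Why: Ley–Griffith oxidation is neutral and should give the aldehyde without opening the acid-sensitive trisubstituted epoxide; the α-carbon is quaternary, so it cannot epimerise (the descriptor changes only through ligand priority).

Step 5
Reactants: 7 epoxy aldehyde
Product: 8 (2S,3S)-2-ethenyl-2-methyl-3-[(3E,7E)-3,7-dimethyl-11-(trimethylsilyl)undeca-3,7-dien-10-yn-1-yl]oxirane
Conditions: Ph3PCH3Br, KN(SiMe3)2, THF, −78 °C to 0 °C
Reagents that add atoms: methyltriphenylphosphonium bromide, C[P+](c1ccccc1)(c1ccccc1)c1ccccc1.[Br-]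
Why: Wittig methylenation of the non-enolisable epoxy aldehyde should give the vinyl epoxide, the epoxide and the silyl alkyne being inert to the unstabilised ylide at low temperature.

Step 6
Reactants: 8 vinyl epoxide
Product: 9 (4S,5S)-4-ethenyl-4-methyl-5-[(3E,7E)-3,7-dimethyl-11-(trimethylsilyl)undeca-3,7-dien-10-yn-1-yl]-1,3-dioxolan-2-one
Conditions: Pd2(dba)3·CHCl3 (2.5 mol%), P(OiPr)3 (15 mol%), CO2 (1 atm), THF, 0 °C to rt
Reagents that add atoms: carbon dioxide, O=C=O
Why: In this palladium-catalysed CO2 insertion into a vinyl epoxide (Tsuji–Trost-type ionisation), zerovalent palladium opens the allylic C–O bond at the quaternary carbon with inversion, the C-10' alkoxide captures CO2 and the carbonate closes on the nearer allyl terminus anti to palladium, so the five-membered carbonate should form with net retention and the E-derived epoxide becomes the protected (S,S) syn-diol.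

Step 7
Reactants: 9 vinyl carbonate; 10 1-bromo-2-methylprop-1-ene
Product: 12 (4S,5S)-4-methyl-4-(4-methylpent-3-en-1-yl)-5-[(3E,7E)-3,7-dimethyl-11-(trimethylsilyl)undeca-3,7-dien-10-yn-1-yl]-1,3-dioxolan-2-one, via alkyl-9-BBN borane 11 (not isolated)
Conditions: 9-BBN, THF, 0 °C to rt; then 10, Pd(dppf)Cl2 (5 mol%), AsPh3, K3PO4, DMF/H2O, rt
Reagents that add atoms: none
Why: 9-BBN should hydroborate only the monosubstituted vinyl group (not the trisubstituted alkenes or the silyl alkyne) with boron on the terminal carbon, and B-alkyl Suzuki–Miyaura coupling with the vinyl bromide then forms the C-13'–C-14' bond and completes the prenyl terminus, which has no geometry to control.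

Step 8
Reactants: 12 silyl alkyne carbonate
Product: 13 (4E,8E,12S,13S)-5,9,13,17-tetramethyloctadeca-4,8,16-trien-1-yne-12,13-diol
Conditions: K2CO3, MeOH, rt
Reagents that add atoms: none
Why: Base-catalysed methanolysis should remove the alkynyl silyl group (protodesilylation) and transesterify the cyclic carbonate to dimethyl carbonate in one operation, breaking no bond at a stereocentre.

Step 9
Reactants: 14 (E)-1-bromoprop-1-ene; 15 hexacarbonylchromium
Product: 18 pentacarbonyl[(E)-1-methoxybut-2-en-1-ylidene]chromium, via (E)-prop-1-enyllithium 16 (not isolated), via lithium acylchromate 17 (not isolated)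
Conditions: 14, t-BuLi (2 equiv), Et2O, −78 °C; 15, Et2O, 0 °C to rt; then Me3OBF4, CH2Cl2/H2O, 0 °C
Reagents that add atoms: trimethyloxonium tetrafluoroborate, C[O+](C)C.F[B-](F)(F)F
Why: Fischer carbene synthesis: bromine–lithium exchange with retention of the E geometry, addition of the alkenyllithium to a CO ligand of Cr(CO)6 and O-methylation of the acylchromate with Meerwein's salt should give the alkenyl(methoxy)carbene complex.

Step 10
Reactants: 13 alkyne diol; 18 propenyl(methoxy)carbene chromium complex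
Product: 21 2-[(2E,6E,10S,11S)-10,11-dihydroxy-3,7,11,15-tetramethylhexadeca-2,6,14-trien-1-yl]-6-methylcyclohexa-2,5-diene-1,4-dione, via tricarbonylchromium phenol complex 19 (not isolated), via 4-methoxyphenol 20 (not isolated)
Conditions: 18 (1.5 equiv), THF (0.05 M), 50 °C, argon; then (NH4)2Ce(NO3)6 (5.5 equiv, in portions), MeCN/H2O, 0 °C
Reagents that add atoms: water, O
Why: Thermal loss of one CO from 18 lets the terminal alkyne of 13 coordinate and insert into the Cr=C bond with its unsubstituted carbon next to the former carbene carbon; CO insertion gives a chromium-bound dienylketene whose 6π-electrocyclisation onto the propenyl β-carbon and tautomerisation should deliver the complexed 4-methoxyphenol 19, after which tetravalent cerium removes the metal (20) and oxidises the p-methoxyphenol to the quinone with loss of methanol. The closest known reaction type is the Dötz benzannulation of an alkenyl(alkoxy)carbene chromium complex with a terminal alkyne followed by oxidative work-up, which is established for 1,4-enynes leading to prenylated quinones. The six-membered ring is closed by a formal [3+2+1] union (three carbons from the carbene ligand, two from the alkyne, one from CO), the last bond (C-1 to C-2) by 6π-electrocyclic closure. No stereocentre is formed, and the (10'S,11'S)-diol and the E alkenes are not involved. The step needs regioselective alkyne insertion, secured by the terminal alkyne, whose substituted carbon ends up next to the CO-derived C-1 so that chain and methyl flank the same carbonyl; it also needs the oxidant to spare the glycol and the alkenes, which rests on the much faster electron transfer from the electron-rich arene at 0 °C with a limited charge of oxidant.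

Compound list
1 | (2E,6E)-1-bromo-3,7,11-trimethyldodeca-2,6,10-triene (farnesyl bromide) | CC(C)=CCC/C(C)=C/CC/C(C)=C/CBr | starting material
2 | ethynyltrimethylsilane | C#C[Si](C)(C)C | starting material
3 | bromo[(trimethylsilyl)ethynyl]magnesium | C[Si](C)(C)C#C[Mg]Br | intermediate
4 | trimethyl[(4E,8E)-5,9,13-trimethyltetradeca-4,8,12-trien-1-yn-1-yl]silane | CC(C)=CCC/C(C)=C/CC/C(C)=C/CC#C[Si](C)(C)C | intermediate
5 | (2E,6E,10E)-2,6,10-trimethyl-14-(trimethylsilyl)tetradeca-2,6,10-trien-13-yn-1-ol | OC/C(C)=C/CC/C(C)=C/CC/C(C)=C/CC#C[Si](C)(C)C | intermediate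
6 | [(2S,3S)-3-[(3E,7E)-3,7-dimethyl-11-(trimethylsilyl)undeca-3,7-dien-10-yn-1-yl]-2-methyloxiran-2-yl]methanol | OC[C@]1(C)O[C@H]1CC/C(C)=C/CC/C(C)=C/CC#C[Si](C)(C)C | intermediate
7 | (2R,3S)-3-[(3E,7E)-3,7-dimethyl-11-(trimethylsilyl)undeca-3,7-dien-10-yn-1-yl]-2-methyloxirane-2-carbaldehyde | O=C[C@]1(C)O[C@H]1CC/C(C)=C/CC/C(C)=C/CC#C[Si](C)(C)C | intermediate
8 | (2S,3S)-2-ethenyl-2-methyl-3-[(3E,7E)-3,7-dimethyl-11-(trimethylsilyl)undeca-3,7-dien-10-yn-1-yl]oxirane | C=C[C@]1(C)O[C@H]1CC/C(C)=C/CC/C(C)=C/CC#C[Si](C)(C)C | intermediate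
9 | (4S,5S)-4-ethenyl-4-methyl-5-[(3E,7E)-3,7-dimethyl-11-(trimethylsilyl)undeca-3,7-dien-10-yn-1-yl]-1,3-dioxolan-2-one | C=C[C@]1(C)OC(=O)O[C@H]1CC/C(C)=C/CC/C(C)=C/CC#C[Si](C)(C)C | intermediate
10 | 1-bromo-2-methylprop-1-ene | CC(C)=CBr | starting material
11 | (4S,5S)-4-[2-(9-borabicyclo[3.3.1]nonan-9-yl)ethyl]-4-methyl-5-[(3E,7E)-3,7-dimethyl-11-(trimethylsilyl)undeca-3,7-dien-10-yn-1-yl]-1,3-dioxolan-2-one | C1CC2CCCC(C1)B2CC[C@]1(C)OC(=O)O[C@H]1CC/C(C)=C/CC/C(C)=C/CC#C[Si](C)(C)C | intermediate
12 | (4S,5S)-4-methyl-4-(4-methylpent-3-en-1-yl)-5-[(3E,7E)-3,7-dimethyl-11-(trimethylsilyl)undeca-3,7-dien-10-yn-1-yl]-1,3-dioxolan-2-one | CC(C)=CCC[C@]1(C)OC(=O)O[C@H]1CC/C(C)=C/CC/C(C)=C/CC#C[Si](C)(C)C | intermediate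
13 | (4E,8E,12S,13S)-5,9,13,17-tetramethyloctadeca-4,8,16-trien-1-yne-12,13-diol | CC(C)=CCC[C@](C)(O)[C@@H](O)CC/C(C)=C/CC/C(C)=C/CC#C | intermediate
14 | (E)-1-bromoprop-1-ene | C/C=C/Br | starting material
15 | hexacarbonylchromium, Cr(CO)6 | O=C=[Cr](=C=O)(=C=O)(=C=O)(=C=O)=C=O | starting material
16 | (E)-prop-1-en-1-yllithium | [Li]/C=C/C | intermediate
17 | lithium pentacarbonyl[(E)-1-oxidobut-2-en-1-ylidene]chromate | [Li+].C/C=C/C([O-])=[Cr](=C=O)(=C=O)(=C=O)(=C=O)=C=O | intermediate
18 | pentacarbonyl[(E)-1-methoxybut-2-en-1-ylidene]chromium | C/C=C/C(OC)=[Cr](=C=O)(=C=O)(=C=O)(=C=O)=C=O | intermediate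
19 | tricarbonyl(η6-arene)chromium complex of phenol 20 (SMILES shows the arene and Cr(CO)3 as two parts) | CC(C)=CCC[C@](C)(O)[C@@H](O)CC/C(C)=C/CC/C(C)=C/Cc1cc(OC)cc(C)c1O.O=C=[Cr](=C=O)=C=O | intermediate
20 | 2-[(2E,6E,10S,11S)-10,11-dihydroxy-3,7,11,15-tetramethylhexadeca-2,6,14-trien-1-yl]-4-methoxy-6-methylphenol | CC(C)=CCC[C@](C)(O)[C@@H](O)CC/C(C)=C/CC/C(C)=C/Cc1cc(OC)cc(C)c1O | intermediate
21 | 2-[(2E,6E,10S,11S)-10,11-dihydroxy-3,7,11,15-tetramethylhexadeca-2,6,14-trien-1-yl]-6-methylcyclohexa-2,5-diene-1,4-dione | CC(C)=CCC[C@](C)(O)[C@@H](O)CC/C(C)=C/CC/C(C)=C/CC1=CC(=O)C=C(C)C1=O | target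

Total step count: 10. Longest linear sequence: 9 steps (steps 1 to 8, then step 10); step 9 is a one-step side branch.

Steps most likely to fail

Step 10. Tetravalent cerium may begin oxidative cleavage of the vicinal diol during the work-up, or a hydroxyl group may trap the ketene intermediate. The fallback masks the diol and sets out from 13. 2,2-Dimethoxypropane and pyridinium p-toluenesulfonate in CH2Cl2 should give the acetonide-protected alkyne F1. The same benzannulation with 18 should then lead through the tricarbonylchromium complex of the acetonide phenol F2 and the acetonide phenol F3 to the acetonide quinone F4 after cerium oxidation. Aqueous acetic acid in THF removes the acetonide, and the route is rejoined at 21.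

Step 6. The π-allylpalladium intermediate may lose facial integrity by π–σ–π equilibration through its unsubstituted terminus, or the allylic carbonate may ionise again, either of which would scramble C-11'; β-hydride elimination to a dienol may also compete. The fallback avoids palladium at the stereocentre and sets out from 8. Hydroboration with 9-BBN should give the epoxy alkylborane F5, which is coupled with 10 under the conditions of step 7 to the prenylated epoxide F6. Halide-catalysed cycloaddition of CO2 to this epoxide (Bu4NBr, ZnBr2, CO2 under pressure, 80 °C) is a double inversion at C-10' with net retention and should return the route to 12.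

Step 2. The allylic oxidation may attack the doubly activated C-1' methylene or an inner allylic position, over-oxidise to the enal, or stall. The fallback rebuilds the allylic alcohol by cleavage and olefination and sets out from 4. NBS in aqueous THF should give the terminal bromohydrin F7, and NaH in THF closes it to the terminal epoxide F8. H5IO6 cleaves this to the trisnor aldehyde F9, and the stabilised ylide Ph3P=C(CH3)CO2Et gives the (E)-enoate F10. Reduction with i-Bu2AlH at −78 °C rejoins the route at 5.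

Further compounds
F1 | step 10 | (4S,5S)-5-[(3E,7E)-3,7-dimethylundeca-3,7-dien-10-yn-1-yl]-2,2,4-trimethyl-4-(4-methylpent-3-en-1-yl)-1,3-dioxolane | CC(C)=CCC[C@]1(C)OC(C)(C)O[C@H]1CC/C(C)=C/CC/C(C)=C/CC#C
F2 | step 10 | tricarbonyl(η6-arene)chromium complex of phenol F3 | CC(C)=CCC[C@]1(C)OC(C)(C)O[C@H]1CC/C(C)=C/CC/C(C)=C/Cc1cc(OC)cc(C)c1O.O=C=[Cr](=C=O)=C=O
F3 | step 10 | 4-methoxy-2-methyl-6-{(2E,6E)-3,7-dimethyl-9-[(4S,5S)-2,2,5-trimethyl-5-(4-methylpent-3-en-1-yl)-1,3-dioxolan-4-yl]nona-2,6-dien-1-yl}phenol | CC(C)=CCC[C@]1(C)OC(C)(C)O[C@H]1CC/C(C)=C/CC/C(C)=C/Cc1cc(OC)cc(C)c1O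
F4 | step 10 | 2-methyl-6-{(2E,6E)-3,7-dimethyl-9-[(4S,5S)-2,2,5-trimethyl-5-(4-methylpent-3-en-1-yl)-1,3-dioxolan-4-yl]nona-2,6-dien-1-yl}cyclohexa-2,5-diene-1,4-dione | CC(C)=CCC[C@]1(C)OC(C)(C)O[C@H]1CC/C(C)=C/CC/C(C)=C/CC1=CC(=O)C=C(C)C1=O
F5 | step 6 | 9-{2-[(2S,3S)-3-[(3E,7E)-3,7-dimethyl-11-(trimethylsilyl)undeca-3,7-dien-10-yn-1-yl]-2-methyloxiran-2-yl]ethyl}-9-borabicyclo[3.3.1]nonane | C1CC2CCCC(C1)B2CC[C@]1(C)O[C@H]1CC/C(C)=C/CC/C(C)=C/CC#C[Si](C)(C)C
F6 | step 6 | (2S,3S)-2-methyl-2-(4-methylpent-3-en-1-yl)-3-[(3E,7E)-3,7-dimethyl-11-(trimethylsilyl)undeca-3,7-dien-10-yn-1-yl]oxirane | CC(C)=CCC[C@]1(C)O[C@H]1CC/C(C)=C/CC/C(C)=C/CC#C[Si](C)(C)C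
F7 | step 2 | (6E,10E)-3-bromo-2,6,10-trimethyl-14-(trimethylsilyl)tetradeca-6,10-dien-13-yn-2-ol (racemic) | CC(C)(O)C(Br)CC/C(C)=C/CC/C(C)=C/CC#C[Si](C)(C)C
F8 | step 2 | 2,2-dimethyl-3-[(3E,7E)-3,7-dimethyl-11-(trimethylsilyl)undeca-3,7-dien-10-yn-1-yl]oxirane (racemic) | CC1(C)OC1CC/C(C)=C/CC/C(C)=C/CC#C[Si](C)(C)C
F9 | step 2 | (4E,8E)-4,8-dimethyl-12-(trimethylsilyl)dodeca-4,8-dien-11-ynal | O=CCC/C(C)=C/CC/C(C)=C/CC#C[Si](C)(C)C
F10 | step 2 | ethyl (2E,6E,10E)-2,6,10-trimethyl-14-(trimethylsilyl)tetradeca-2,6,10-trien-13-ynoate | CCOC(=O)/C(C)=C/CC/C(C)=C/CC/C(C)=C/CC#C[Si](C)(C)C
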